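Take the last two isomer readings of the zeta run and turn them into a flow in molar terms, because we shall reckon this flask with that flow.

| flask | substrate | remark | time |
|---|---|---|---|
| zeta | 0.80 M | run made earlier |  |
| flask | 0.40 M |  | 4.0 min |

zeta run (percent of the substrate charged)

| time / s | target / % | isomer of the product / % |
|---|---|---|
| 10.0 | 40.2 | 7.9 |
| 12.0 | 43.9 | 7.0 |
| 20.0 | 52.1 | 10.2 |
| 30.0 | 57.3 | 12.7 |
| 50.0 | 63.6 | 16.6 |
| 80.0 | 66.5 | 19.0 |

(readings scatter by 1 percentage point)

- a reading or a percentage of target counts all its forms, free or not

- ratio of target to isomer of the product at 0.40 s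
- ratio of target to isomer of the product at 4.0 min

At the start we compare rates, and the earliest readings come nearest to doing so. Target over isomer of the product, summed over the first two readings, is our selectivity factor, and we take it as our answer for 0.40 s:

early ratio = 5.64

The comparison then drifts: the zeta ratio reads 3.50 at 80.0 s. We name the stream the molar gain of isomer of the product per second between the last two readings:

stream = 0.640 mM s⁻¹

It is rough, a gain of 2.4 percentage points between readings scattering by 1 point. Target is counted free or not, so we suppose that free target stands at a level apart from the charge and that the stream stays the same in the flask.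

Two extreme flasks bound 4.0 min. If the stream stops, the ratio stays at 3.50. If it runs throughout, on top of the last reading:

isomer = 57.4% of a recovered 85.5%, ratio 0.490

That counts the stream twice up to 80.0 s. Removing this gives 0.917, and we commit to a ratio between these last two.

The forecast, on “parallel routes”, gives 3.5 (2.8 to 4.6) and 1.45 (1.2 to 1.9). The flask gives 6.20 and 0.556.

    substrate ⇌ target (K = 0.460, k = 0.0862 s⁻¹)
    substrate ⇌ isomer of the product (K = 19.0, k = 0.0127 s⁻¹)
    target ⇌ isomer of the product (k = 0.0356 s⁻¹)
    substrate ⇌ dormant form (K = 1.30, k = 0.0629 s⁻¹)
    crystals ⇌ target, rate k5*(cs5 - [target]) while solid is left; crystals form when [target] > cs5 (solubility = 15.0 mM, k = 3.88 s⁻¹)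

From 2.00 min to 4.00 min, isomer of the product in the flask rose from 34.2% to 53.3%, which is 0.637 mM s⁻¹, while crystals fell from 43.6% to 25.9%. In the neighbouring flask charged with 1.6 M, the stream reckons to 9.6 points on top of the last zeta reading of 19.0% isomer of the product. That neighbouring flask ends with 21.1% isomer of the product, 2.1 points above that reading, and with 74.4% target, 73.4% of it as crystals, a ratio of 3.52.

The readings come from a simulation with made-up constants, and the scatter is random.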